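**Retrosynthetic overview**
1. The cis-fused 6,12-lactone is made last among the rings: a temporary cis 8,12-lactone is transposed to O6 by SN2 displacement of a C6 mesylate, so C6–O is first built with the opposite configuration; O8 acylation and C14/C15 adjustment follow.
2. Key disconnection C7–C8: intramolecular indium Barbier allylation of the C8 aldehyde by a (Z)-2-(bromomethyl)enoate closes the ten-membered carbocycle, sets C7 and C8 and creates the C11=C13 methylene.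
3. Enabling feature: the allyl bromide unit C13(Br)–C11(CO2Me)=C7 next to the C6 silyloxy stereocentre, the C8 aldehyde at the other chain end, and the two ring-cis trisubstituted alkenes C4=C5 and C1=C10 that fold the open chain.
4. Open chain: B-alkyl Suzuki coupling (C3–C4) of a Wittig-derived diene with a (Z)-iodoalkene, enantioselective propiolate alkynylation (C6), hydroalumination–iodination and Stille coupling (C13).
5. Ring order: ten-membered carbocycle, then temporary 8,12-γ-lactone (both in step 15), then final 6,12-γ-lactone (step 17).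

Key step: step 15

Remark: germacrane numbering is used for atom labels; CIP descriptors at C7 change where only substituent priorities change; 2 and 9 are taken as purchasable; TBS = tert-butyldimethylsilyl, TBDPS = tert-butyldiphenylsilyl, TES = triethylsilyl, PMB = 4-methoxybenzyl.

Step 1
Reactants: 1 ethyl (triphenylphosphoranylidene)acetate; 2 1-((2-bromoethoxy)methyl)-4-methoxybenzene
Product: 4 ethyl 4-((4-methoxybenzyl)oxy)-2-(triphenylphosphoranylidene)butanoate, via phosphonium bromide 3 (not isolated)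
Conditions: NaI (10 mol %), MeCN, 80 °C; then aq NaOH, CH2Cl2, 0 °C
Reagents that add atoms: none
Why: C-alkylation of the stabilised ylide and deprotonation of the phosphonium salt (ylide alkylation) should give the α-substituted ylide that carries C8, C9, C10 and C14.

Step 2
Reactants: 4 ethyl 4-((4-methoxybenzyl)oxy)-2-(triphenylphosphoranylidene)butanoate; 5 acrolein
Product: 6 ethyl (E)-2-(2-((4-methoxybenzyl)oxy)ethyl)penta-2,4-dienoate
Conditions: CH2Cl2, rt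
Reagents that add atoms: none
Why: Wittig olefination with a stabilised α-substituted ylide should give the E-enoate (ester trans to the vinyl group), which fixes the ring-cis geometry of C1=C10.

Step 3
Reactants: 6 ethyl (E)-2-(2-((4-methoxybenzyl)oxy)ethyl)penta-2,4-dienoate
Product: 7 (E)-2-(2-((4-methoxybenzyl)oxy)ethyl)penta-2,4-dien-1-ol
Conditions: DIBAL-H (i-Bu2AlH), CH2Cl2, −78 °C
Reagents that add atoms: none
Why: DIBAL-H 1,2-reduction of the conjugated ester gives the allylic alcohol and leaves the diene and the PMB ether untouched.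

Step 4
Reactants: 7 (E)-2-(2-((4-methoxybenzyl)oxy)ethyl)penta-2,4-dien-1-ol
Product: 8 (E)-tert-butyl((2-(2-((4-methoxybenzyl)oxy)ethyl)penta-2,4-dien-1-yl)oxy)dimethylsilane
Conditions: TBSCl, imidazole, DMF, 0 °C
Reagents that add atoms: tert-butyldimethylsilyl chloride, CC(C)(C)[Si](C)(C)Cl
Why: Silyl ether formation protects O14 until step 19.

Step 5
Reactants: 9 4-((tert-butyldiphenylsilyl)oxy)but-2-yn-1-ol
Product: 11 (Z)-4-((tert-butyldiphenylsilyl)oxy)-3-iodobut-2-en-1-ol, via alkenylaluminate 10 (not isolated)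
Conditions: Red-Al, NaAlH2(OCH2CH2OMe)2, THF, 0 °C; then I2, −78 to 0 °C
Reagents that add atoms: iodine, II
Why: Hydroxyl-directed trans-hydroalumination puts aluminium on the distal alkyne carbon in a five-membered alkenylaluminate, and iodination with retention should give the Z-iodide that carries the C4=C5 geometry.

Step 6
Reactants: 8 (E)-tert-butyl((2-(2-((4-methoxybenzyl)oxy)ethyl)penta-2,4-dien-1-yl)oxy)dimethylsilane; 11 (Z)-4-((tert-butyldiphenylsilyl)oxy)-3-iodobut-2-en-1-ol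
Product: 13 (2E,6E)-7-(TBSOCH2)-3-(TBDPSOCH2)-9-(PMBO)nona-2,6-dien-1-ol, via alkyl-9-BBN 12 (not isolated)
Conditions: 9-BBN, THF, 0 °C to rt; then 11, Pd(dppf)Cl2 (5 mol %), AsPh3, Cs2CO3, DMF–H2O, rt
Reagents that add atoms: none
Why: 9-BBN adds selectively to the terminal alkene of the diene, and the B-alkyl Suzuki–Miyaura coupling joins C3 to C4 with retention of the iodoalkene geometry.

Step 7
Reactants: 13 (2E,6E)-7-(TBSOCH2)-3-(TBDPSOCH2)-9-(PMBO)nona-2,6-dien-1-ol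
Product: 14 (2E,6E)-7-(TBSOCH2)-3-(TBDPSOCH2)-9-(PMBO)nona-2,6-dienal
Conditions: MnO2, CH2Cl2, rt
Reagents that add atoms: none
Why: MnO2 oxidises the allylic alcohol chemoselectively to the enal without moving the trisubstituted double bond.

Step 8
Reactants: 14 (2E,6E)-7-(TBSOCH2)-3-(TBDPSOCH2)-9-(PMBO)nona-2,6-dienal; 15 methyl propiolate
Product: 16 methyl (S,5E,9E)-10-(TBSOCH2)-6-(TBDPSOCH2)-4-hydroxy-12-(PMBO)dodeca-5,9-dien-2-ynoate
Conditions: (R,R)-ProPhenol (20 mol %), Me2Zn (3 equiv), toluene, 4 °C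
Reagents that add atoms: none
Why: Zinc–ProPhenol catalysed enantioselective alkynylation of the enal sets C6 as the S-carbinol, the epimer of the target configuration that step 17 inverts; the (R,R)-ligand is expected to give this sense, which is checked by MTPA ester analysis, and the S,S-ligand is used if it proves otherwise.

Step 9
Reactants: 16 methyl (S,5E,9E)-10-(TBSOCH2)-6-(TBDPSOCH2)-4-hydroxy-12-(PMBO)dodeca-5,9-dien-2-ynoate
Product: 18 methyl (S,2Z,5E,9E)-10-(TBSOCH2)-6-(TBDPSOCH2)-4-hydroxy-2-iodo-12-(PMBO)dodeca-2,5,9-trienoate, via alkenylaluminate 17 (not isolated)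
Conditions: Red-Al, NaAlH2(OCH2CH2OMe)2, THF, −78 °C; then I2, −78 °C
Reagents that add atoms: iodine, II
Why: Alkoxide-directed trans-hydroalumination of the γ-hydroxy ynoate delivers hydride to C7, and iodination of the C11–Al bond with retention should give the 2-iodo enoate with the ester trans to C6.

Step 10
Reactants: 18 methyl (S,2Z,5E,9E)-10-(TBSOCH2)-6-(TBDPSOCH2)-4-hydroxy-2-iodo-12-(PMBO)dodeca-2,5,9-trienoate
Product: 19 methyl (S,2Z,5E,9E)-10-(TBSOCH2)-6-(TBDPSOCH2)-2-iodo-12-(PMBO)-4-(TESO)dodeca-2,5,9-trienoate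
Conditions: TESOTf, 2,6-lutidine, CH2Cl2, −78 °C
Reagents that add atoms: triethylsilyl trifluoromethanesulfonate, CC[Si](CC)(CC)OS(=O)(=O)C(F)(F)F
Why: Silyl ether formation masks the C6 hydroxyl, which would otherwise cyclise onto C13 once that carbon carries a leaving group.

Step 11
Reactants: 19 methyl (S,2Z,5E,9E)-10-(TBSOCH2)-6-(TBDPSOCH2)-2-iodo-12-(PMBO)-4-(TESO)dodeca-2,5,9-trienoate
Product: 20 methyl (S,2E,5E,9E)-10-(TBSOCH2)-6-(TBDPSOCH2)-2-(hydroxymethyl)-12-(PMBO)-4-(TESO)dodeca-2,5,9-trienoate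
Conditions: Bu3SnCH2OH, Pd(PPh3)4 (10 mol %), toluene, 80 °C
Reagents that add atoms: (tributylstannyl)methanol, CCCC[Sn](CCCC)(CCCC)CO
Why: Stille coupling with the hydroxymethylstannane installs C13 with retention of alkene geometry.

Step 12
Reactants: 20 methyl (S,2E,5E,9E)-10-(TBSOCH2)-6-(TBDPSOCH2)-2-(hydroxymethyl)-12-(PMBO)-4-(TESO)dodeca-2,5,9-trienoate
Product: 21 methyl (S,2Z,5E,9E)-2-(bromomethyl)-10-(TBSOCH2)-6-(TBDPSOCH2)-12-(PMBO)-4-(TESO)dodeca-2,5,9-trienoate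
Conditions: CBr4, PPh3, 2,6-lutidine, CH2Cl2, 0 °C
Reagents that add atoms: carbon tetrabromide, BrC(Br)(Br)Br
Why: Appel bromination converts the primary allylic alcohol into the allylic bromide under neutral conditions.

Step 13
Reactants: 21 methyl (S,2Z,5E,9E)-2-(bromomethyl)-10-(TBSOCH2)-6-(TBDPSOCH2)-12-(PMBO)-4-(TESO)dodeca-2,5,9-trienoate
Product: 22 methyl (S,2Z,5E,9E)-2-(bromomethyl)-10-(TBSOCH2)-6-(TBDPSOCH2)-12-hydroxy-4-(TESO)dodeca-2,5,9-trienoate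
Conditions: DDQ, CH2Cl2–pH 7 buffer, 0 °C
Reagents that add atoms: none
Why: Oxidative PMB ether cleavage with DDQ frees the C8 alcohol and leaves the silyl ethers and the allylic bromide intact.

Step 14
Reactants: 22 methyl (S,2Z,5E,9E)-2-(bromomethyl)-10-(TBSOCH2)-6-(TBDPSOCH2)-12-hydroxy-4-(TESO)dodeca-2,5,9-trienoate
Product: 23 methyl (S,2Z,5E,9E)-2-(bromomethyl)-10-(TBSOCH2)-6-(TBDPSOCH2)-12-oxo-4-(TESO)dodeca-2,5,9-trienoate
Conditions: Dess–Martin periodinane, NaHCO3, CH2Cl2, 0 °C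
Reagents that add atoms: none
Why: Buffered Dess–Martin oxidation gives the β,γ-unsaturated aldehyde without base, so C1=C10 should not move into conjugation; the aldehyde is used at once.

Step 15
Reactants: 23 methyl (S,2Z,5E,9E)-2-(bromomethyl)-10-(TBSOCH2)-6-(TBDPSOCH2)-12-oxo-4-(TESO)dodeca-2,5,9-trienoate
Product: 25 (6S,7S,8S,1(10)E,4E)-6-(TESO)-14-(TBSO)-15-(TBDPSO)germacra-1(10),4,11(13)-trien-12,8-olide, via hydroxy ester 24 (not isolated)
Conditions: In powder, THF–H2O (3:1), 0.002 M, slow addition of 23, 25 °C; crude 24 then PPTS (cat.), toluene, 60 °C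
Reagents that add atoms: none
Why: Zerovalent indium inserts into the C13–Br bond and the (2-methoxycarbonyl)allylindium adds through its γ-carbon C7 to the C8 aldehyde in a chelated six-membered chair transition state (SE2'), moving the double bond to C11=C13; the closest known reaction is the indium- or zinc-mediated Barbier (intramolecular Reformatsky-type) allylation of 2-(bromomethyl)alk-2-enoates, used to close carbocycles fused to α-methylene lactones up to macrocycles. The ten-membered carbocycle closes in the 10-exo-trig mode at the aldehyde carbon, and the temporary γ-lactone then closes by 5-exo-trig attack of O8 on the ester. C8 is set relative to C7 by the Z geometry of the allyl unit (C6 axial and C9 equatorial in the chair), which gives the 7,8-syn relationship of the target. C7 is set by C6: allylic 1,3-strain and the tether hold C5 near the plane of the allyl unit and turn the silyloxy group away, so the aldehyde should enter past the C6 hydrogen and give the 6S,7S,8S isomer, whose C6 is corrected in step 17. The step needs γ- over α-attack, ring closure over oligomerisation and one face of C7; the cyclic transition state, high dilution together with the two ring-cis trisubstituted alkenes that fold the chain, and the C6 stereocentre secure these.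

Step 16
Reactants: 25 (6S,7S,8S,1(10)E,4E)-6-(TESO)-14-(TBSO)-15-(TBDPSO)germacra-1(10),4,11(13)-trien-12,8-olide
Product: 26 (6S,7R,8S,1(10)E,4E)-6-hydroxy-14-(TBSO)-15-(TBDPSO)germacra-1(10),4,11(13)-trien-12,8-olide
Conditions: PPTS, MeOH, 0 °C
Reagents that add atoms: none
Why: Mild acid-catalysed methanolysis (silyl ether cleavage) removes the secondary triethylsilyl ether while the primary TBS and TBDPS ethers survive; no stereocentre is touched.

Step 17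
Reactants: 26 (6S,7R,8S,1(10)E,4E)-6-hydroxy-14-(TBSO)-15-(TBDPSO)germacra-1(10),4,11(13)-trien-12,8-olide
Product: 29 (6R,7S,8S,1(10)E,4E)-8-hydroxy-14-(TBSO)-15-(TBDPSO)germacra-1(10),4,11(13)-trien-12,6-olide, via mesylate 27 (not isolated), via lithium carboxylate 28 (not isolated)
Conditions: MsCl, Et3N, CH2Cl2, −40 °C; then LiOH (1.1 equiv), THF–H2O, 0 °C
Reagents that add atoms: lithium hydroxide, [Li+].[OH-]
Why: Saponification of the temporary lactone frees the C12 carboxylate, which displaces the allylic C6 mesylate in a 5-exo-tet SN2 lactonisation with inversion, so the 6,12-lactone forms cis-fused (6R) and O8 is released (lactone transposition).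

Step 18
Reactants: 29 (6R,7S,8S,1(10)E,4E)-8-hydroxy-14-(TBSO)-15-(TBDPSO)germacra-1(10),4,11(13)-trien-12,6-olide
Product: 30 (6R,7S,8S,1(10)E,4E)-8-(3-methylbutanoyloxy)-14-(TBSO)-15-(TBDPSO)germacra-1(10),4,11(13)-trien-12,6-olide
Conditions: (i-BuCO)2O, DMAP (cat.), Et3N, CH2Cl2, 0 °C
Reagents that add atoms: 3-methylbutanoic anhydride, CC(C)CC(=O)OC(=O)CC(C)C
Why: DMAP-catalysed acylation of the secondary C8 alcohol installs the 3-methylbutanoate at low temperature, before the lactone can migrate.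

Step 19
Reactants: 30 (6R,7S,8S,1(10)E,4E)-8-(3-methylbutanoyloxy)-14-(TBSO)-15-(TBDPSO)germacra-1(10),4,11(13)-trien-12,6-olide
Product: 31 (6R,7S,8S,1(10)E,4E)-14-hydroxy-8-(3-methylbutanoyloxy)-15-(TBDPSO)germacra-1(10),4,11(13)-trien-12,6-olide
Conditions: CSA (cat.), MeOH–CH2Cl2, 0 °C
Reagents that add atoms: none
Why: Acid-catalysed methanolysis cleaves the primary allylic TBS ether selectively in the presence of the TBDPS ether (selective silyl ether cleavage).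

Step 20
Reactants: 31 (6R,7S,8S,1(10)E,4E)-14-hydroxy-8-(3-methylbutanoyloxy)-15-(TBDPSO)germacra-1(10),4,11(13)-trien-12,6-olide
Product: 32 (6R,7S,8S,1(10)E,4E)-8-(3-methylbutanoyloxy)-14-oxo-15-(TBDPSO)germacra-1(10),4,11(13)-trien-12,6-olide
Conditions: MnO2, CH2Cl2, rt
Reagents that add atoms: none
Why: MnO2 oxidises the allylic alcohol to the enal and does not touch the lactone or the ester.

Step 21
Reactants: 32 (6R,7S,8S,1(10)E,4E)-8-(3-methylbutanoyloxy)-14-oxo-15-(TBDPSO)germacra-1(10),4,11(13)-trien-12,6-olide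
Product: 33 (6R,7S,8S,1(10)E,4E)-15-hydroxy-8-(3-methylbutanoyloxy)-14-oxogermacra-1(10),4,11(13)-trien-12,6-olide (CNP0345200.6)
Conditions: HF·pyridine, pyridine, THF, 0 °C to rt
Reagents that add atoms: none
Why: Fluoride-mediated desilylation under non-basic conditions removes the TBDPS group without acyl migration or conjugate addition to the methylene lactone.

**Compound list**
1 | ethyl (triphenylphosphoranylidene)acetate | CCOC(=O)C=P(c1ccccc1)(c1ccccc1)c1ccccc1 | starting material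
2 | 1-((2-bromoethoxy)methyl)-4-methoxybenzene | COc1ccc(COCCBr)cc1 | starting material
3 | (1-ethoxy-4-((4-methoxybenzyl)oxy)-1-oxobutan-2-yl)triphenylphosphonium bromide | CCOC(=O)C(CCOCc1ccc(OC)cc1)[P+](c1ccccc1)(c1ccccc1)c1ccccc1.[Br-] | intermediate
4 | ethyl 4-((4-methoxybenzyl)oxy)-2-(triphenylphosphoranylidene)butanoate | CCOC(=O)C(CCOCc1ccc(OC)cc1)=P(c1ccccc1)(c1ccccc1)c1ccccc1 | intermediate
5 | acrolein | C=CC=O | starting material
6 | ethyl (E)-2-(2-((4-methoxybenzyl)oxy)ethyl)penta-2,4-dienoate | C=C/C=C(/C(=O)OCC)CCOCc1ccc(OC)cc1 | intermediate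
7 | (E)-2-(2-((4-methoxybenzyl)oxy)ethyl)penta-2,4-dien-1-ol | C=C/C=C(/CO)CCOCc1ccc(OC)cc1 | intermediate
8 | (E)-tert-butyl((2-(2-((4-methoxybenzyl)oxy)ethyl)penta-2,4-dien-1-yl)oxy)dimethylsilane | C=C/C=C(/CO[Si](C)(C)C(C)(C)C)CCOCc1ccc(OC)cc1 | intermediate
9 | 4-((tert-butyldiphenylsilyl)oxy)but-2-yn-1-ol | OCC#CCO[Si](c1ccccc1)(c1ccccc1)C(C)(C)C | starting material
10 | sodium cyclic alkoxy(alkenyl)bis(2-methoxyethoxy)aluminate from 9 | COCCO[Al-]1(OCCOC)OCC=C1CO[Si](c2ccccc2)(c2ccccc2)C(C)(C)C.[Na+] | intermediate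
11 | (Z)-4-((tert-butyldiphenylsilyl)oxy)-3-iodobut-2-en-1-ol | OC/C=C(/CO[Si](c1ccccc1)(c1ccccc1)C(C)(C)C)I | intermediate
12 | B-alkyl-9-borabicyclo[3.3.1]nonane from 8 (boron on C3) | C1CC2CCCC(C1)B2CC/C=C(/CO[Si](C)(C)C(C)(C)C)CCOCc3ccc(OC)cc3 | intermediate
13 | (2E,6E)-7-(TBSOCH2)-3-(TBDPSOCH2)-9-(PMBO)nona-2,6-dien-1-ol | OC/C=C(/CO[Si](c1ccccc1)(c1ccccc1)C(C)(C)C)CC/C=C(/CO[Si](C)(C)C(C)(C)C)CCOCc1ccc(OC)cc1 | intermediate
14 | (2E,6E)-7-(TBSOCH2)-3-(TBDPSOCH2)-9-(PMBO)nona-2,6-dienal | O=C/C=C(/CO[Si](c1ccccc1)(c1ccccc1)C(C)(C)C)CC/C=C(/CO[Si](C)(C)C(C)(C)C)CCOCc1ccc(OC)cc1 | intermediate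
15 | methyl propiolate | C#CC(=O)OC | starting material
16 | methyl (S,5E,9E)-10-(TBSOCH2)-6-(TBDPSOCH2)-4-hydroxy-12-(PMBO)dodeca-5,9-dien-2-ynoate | COC(=O)C#C[C@@H](O)/C=C(/CO[Si](c1ccccc1)(c1ccccc1)C(C)(C)C)CC/C=C(/CO[Si](C)(C)C(C)(C)C)CCOCc1ccc(OC)cc1 | intermediate
17 | sodium cyclic alkoxy(alkenyl)bis(2-methoxyethoxy)aluminate from 16 (Al on C11) | COCCO[Al-]1(OCCOC)O[C@@H](/C=C(/CO[Si](c2ccccc2)(c2ccccc2)C(C)(C)C)CC/C=C(/CO[Si](C)(C)C(C)(C)C)CCOCc2ccc(OC)cc2)C=C1C(=O)OC.[Na+] | intermediate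
18 | methyl (S,2Z,5E,9E)-10-(TBSOCH2)-6-(TBDPSOCH2)-4-hydroxy-2-iodo-12-(PMBO)dodeca-2,5,9-trienoate | COC(=O)/C(I)=C/[C@@H](O)/C=C(/CO[Si](c1ccccc1)(c1ccccc1)C(C)(C)C)CC/C=C(/CO[Si](C)(C)C(C)(C)C)CCOCc1ccc(OC)cc1 | intermediate
19 | methyl (S,2Z,5E,9E)-10-(TBSOCH2)-6-(TBDPSOCH2)-2-iodo-12-(PMBO)-4-(TESO)dodeca-2,5,9-trienoate | COC(=O)/C(I)=C/[C@@H](O[Si](CC)(CC)CC)/C=C(/CO[Si](c1ccccc1)(c1ccccc1)C(C)(C)C)CC/C=C(/CO[Si](C)(C)C(C)(C)C)CCOCc1ccc(OC)cc1 | intermediate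
20 | methyl (S,2E,5E,9E)-10-(TBSOCH2)-6-(TBDPSOCH2)-2-(hydroxymethyl)-12-(PMBO)-4-(TESO)dodeca-2,5,9-trienoate | COC(=O)/C(CO)=C/[C@@H](O[Si](CC)(CC)CC)/C=C(/CO[Si](c1ccccc1)(c1ccccc1)C(C)(C)C)CC/C=C(/CO[Si](C)(C)C(C)(C)C)CCOCc1ccc(OC)cc1 | intermediate
21 | methyl (S,2Z,5E,9E)-2-(bromomethyl)-10-(TBSOCH2)-6-(TBDPSOCH2)-12-(PMBO)-4-(TESO)dodeca-2,5,9-trienoate | COC(=O)/C(CBr)=C/[C@@H](O[Si](CC)(CC)CC)/C=C(/CO[Si](c1ccccc1)(c1ccccc1)C(C)(C)C)CC/C=C(/CO[Si](C)(C)C(C)(C)C)CCOCc1ccc(OC)cc1 | intermediate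
22 | methyl (S,2Z,5E,9E)-2-(bromomethyl)-10-(TBSOCH2)-6-(TBDPSOCH2)-12-hydroxy-4-(TESO)dodeca-2,5,9-trienoate | COC(=O)/C(CBr)=C/[C@@H](O[Si](CC)(CC)CC)/C=C(/CO[Si](c1ccccc1)(c1ccccc1)C(C)(C)C)CC/C=C(/CO[Si](C)(C)C(C)(C)C)CCO | intermediate
23 | methyl (S,2Z,5E,9E)-2-(bromomethyl)-10-(TBSOCH2)-6-(TBDPSOCH2)-12-oxo-4-(TESO)dodeca-2,5,9-trienoate | COC(=O)/C(CBr)=C/[C@@H](O[Si](CC)(CC)CC)/C=C(/CO[Si](c1ccccc1)(c1ccccc1)C(C)(C)C)CC/C=C(/CO[Si](C)(C)C(C)(C)C)CC=O | intermediate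
24 | methyl (6S,7S,8S,1(10)E,4E)-8-hydroxy-6-(TESO)-14-(TBSO)-15-(TBDPSO)germacra-1(10),4,11(13)-trien-12-oate | C=C(C(=O)OC)[C@H]1[C@@H](O)C/C(CO[Si](C)(C)C(C)(C)C)=C\CC/C(CO[Si](c2ccccc2)(c2ccccc2)C(C)(C)C)=C\[C@@H]1O[Si](CC)(CC)CC | intermediate
25 | (6S,7S,8S,1(10)E,4E)-6-(TESO)-14-(TBSO)-15-(TBDPSO)germacra-1(10),4,11(13)-trien-12,8-olide (cis-fused) | C=C1C(=O)O[C@H]2C/C(CO[Si](C)(C)C(C)(C)C)=C\CC/C(CO[Si](c3ccccc3)(c3ccccc3)C(C)(C)C)=C\[C@H](O[Si](CC)(CC)CC)[C@@H]12 | intermediate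
26 | (6S,7R,8S,1(10)E,4E)-6-hydroxy-14-(TBSO)-15-(TBDPSO)germacra-1(10),4,11(13)-trien-12,8-olide | C=C1C(=O)O[C@H]2C/C(CO[Si](C)(C)C(C)(C)C)=C\CC/C(CO[Si](c3ccccc3)(c3ccccc3)C(C)(C)C)=C\[C@H](O)[C@@H]12 | intermediate
27 | 6-O-methanesulfonate of 26 | C=C1C(=O)O[C@H]2C/C(CO[Si](C)(C)C(C)(C)C)=C\CC/C(CO[Si](c3ccccc3)(c3ccccc3)C(C)(C)C)=C\[C@H](OS(C)(=O)=O)[C@@H]12 | intermediate
28 | lithium (6S,7S,8S,1(10)E,4E)-8-hydroxy-6-(methanesulfonyloxy)-14-(TBSO)-15-(TBDPSO)germacra-1(10),4,11(13)-trien-12-oate | [Li+].[O-]C(=O)C(=C)[C@H]1[C@@H](O)C/C(CO[Si](C)(C)C(C)(C)C)=C\CC/C(CO[Si](c2ccccc2)(c2ccccc2)C(C)(C)C)=C\[C@@H]1OS(C)(=O)=O | intermediate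
29 | (6R,7S,8S,1(10)E,4E)-8-hydroxy-14-(TBSO)-15-(TBDPSO)germacra-1(10),4,11(13)-trien-12,6-olide (cis-fused) | C=C1C(=O)O[C@@H]2/C=C(/CO[Si](c3ccccc3)(c3ccccc3)C(C)(C)C)CC/C=C(/CO[Si](C)(C)C(C)(C)C)C[C@H](O)[C@H]12 | intermediate
30 | (6R,7S,8S,1(10)E,4E)-8-(3-methylbutanoyloxy)-14-(TBSO)-15-(TBDPSO)germacra-1(10),4,11(13)-trien-12,6-olide | C=C1C(=O)O[C@@H]2/C=C(/CO[Si](c3ccccc3)(c3ccccc3)C(C)(C)C)CC/C=C(/CO[Si](C)(C)C(C)(C)C)C[C@H](OC(=O)CC(C)C)[C@H]12 | intermediate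
31 | (6R,7S,8S,1(10)E,4E)-14-hydroxy-8-(3-methylbutanoyloxy)-15-(TBDPSO)germacra-1(10),4,11(13)-trien-12,6-olide | C=C1C(=O)O[C@@H]2/C=C(/CO[Si](c3ccccc3)(c3ccccc3)C(C)(C)C)CC/C=C(/CO)C[C@H](OC(=O)CC(C)C)[C@H]12 | intermediate
32 | (6R,7S,8S,1(10)E,4E)-8-(3-methylbutanoyloxy)-14-oxo-15-(TBDPSO)germacra-1(10),4,11(13)-trien-12,6-olide | C=C1C(=O)O[C@@H]2/C=C(/CO[Si](c3ccccc3)(c3ccccc3)C(C)(C)C)CC/C=C(/C=O)C[C@H](OC(=O)CC(C)C)[C@H]12 | intermediate
33 | (6R,7S,8S,1(10)E,4E)-15-hydroxy-8-(3-methylbutanoyloxy)-14-oxogermacra-1(10),4,11(13)-trien-12,6-olide (CNP0345200.6) | C=C1C(=O)O[C@@H]2/C=C(/CO)CC/C=C(/C=O)C[C@H](OC(=O)CC(C)C)[C@H]12 | target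

**Step count and risks**
Total steps: 21. Longest linear sequence: 20 steps (steps 1 to 4, then 6 to 21); step 5 is a one-step side branch.

The three steps most likely to fail, in order of risk:

Step 15. What may go wrong: the allylindium may add to the other face of C7 (facial selectivity with respect to C6 poor or reversed), and ring closure may lose to intermolecular coupling. The fallback switches to the 6-epimeric series with retentive lactonisation. It sets out from enal 14: alkynylation with the enantiomeric ligand gives the (R)-hydroxy ynoate F1. The operations of steps 9 to 14 then give in turn the iodo enoate F2, its triethylsilyl ether F3, the hydroxymethyl enoate F4, the allylic bromide F5, the primary alcohol F6 and the aldehyde F7. Indium ring closure, without the PPTS–toluene treatment, should then give the (6R,7S,8S)-hydroxy ester F8, which is acylated with 3-methylbutanoic anhydride and DMAP to the ester F9. PPTS in MeOH then removes the triethylsilyl group and the freed 6-hydroxyl lactonises with retention, which returns the route at 30.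

Step 17. What may go wrong: ionisation or elimination of the allylic mesylate (loss of configuration at C6, diene formation) and base-induced migration of the lactone between O8 and O6. The fallback is a Mitsunobu lactonisation. It sets out from hydroxy lactone 26: saponification (LiOH, THF–H2O) gives the dihydroxy acid F10, kept as its salt until use. PPh3 and DIAD in THF at 0 °C should activate the allylic 6-hydroxyl, the carboxylate displaces it with inversion, and the route is rejoined at 29.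

Step 9. What may go wrong: over-reduction of the ester and loss of alkene geometry when the alkenylaluminate is iodinated. The fallback is trans-hydrosilylation followed by iododesilylation. It sets out from ynoate 16: [Cp*Ru(MeCN)3]PF6 and benzyldimethylsilane in CH2Cl2 at 0 °C should give by trans-addition the α-silyl enoate F11, with silicon on C11 and cis to C6. N-Iodosuccinimide in MeCN at 0 °C replaces silicon by iodine with retention and returns the route at 18.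

Further compounds
F1 | step 15 | methyl (R,5E,9E)-10-(TBSOCH2)-6-(TBDPSOCH2)-4-hydroxy-12-(PMBO)dodeca-5,9-dien-2-ynoate | COC(=O)C#C[C@H](O)/C=C(/CO[Si](c1ccccc1)(c1ccccc1)C(C)(C)C)CC/C=C(/CO[Si](C)(C)C(C)(C)C)CCOCc1ccc(OC)cc1
F2 | step 15 | methyl (R,2Z,5E,9E)-10-(TBSOCH2)-6-(TBDPSOCH2)-4-hydroxy-2-iodo-12-(PMBO)dodeca-2,5,9-trienoate | COC(=O)/C(I)=C/[C@H](O)/C=C(/CO[Si](c1ccccc1)(c1ccccc1)C(C)(C)C)CC/C=C(/CO[Si](C)(C)C(C)(C)C)CCOCc1ccc(OC)cc1
F3 | step 15 | methyl (R,2Z,5E,9E)-10-(TBSOCH2)-6-(TBDPSOCH2)-2-iodo-12-(PMBO)-4-(TESO)dodeca-2,5,9-trienoate | COC(=O)/C(I)=C/[C@H](O[Si](CC)(CC)CC)/C=C(/CO[Si](c1ccccc1)(c1ccccc1)C(C)(C)C)CC/C=C(/CO[Si](C)(C)C(C)(C)C)CCOCc1ccc(OC)cc1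
F4 | step 15 | methyl (R,2E,5E,9E)-10-(TBSOCH2)-6-(TBDPSOCH2)-2-(hydroxymethyl)-12-(PMBO)-4-(TESO)dodeca-2,5,9-trienoate | COC(=O)/C(CO)=C/[C@H](O[Si](CC)(CC)CC)/C=C(/CO[Si](c1ccccc1)(c1ccccc1)C(C)(C)C)CC/C=C(/CO[Si](C)(C)C(C)(C)C)CCOCc1ccc(OC)cc1
F5 | step 15 | methyl (R,2Z,5E,9E)-2-(bromomethyl)-10-(TBSOCH2)-6-(TBDPSOCH2)-12-(PMBO)-4-(TESO)dodeca-2,5,9-trienoate | COC(=O)/C(CBr)=C/[C@H](O[Si](CC)(CC)CC)/C=C(/CO[Si](c1ccccc1)(c1ccccc1)C(C)(C)C)CC/C=C(/CO[Si](C)(C)C(C)(C)C)CCOCc1ccc(OC)cc1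
F6 | step 15 | methyl (R,2Z,5E,9E)-2-(bromomethyl)-10-(TBSOCH2)-6-(TBDPSOCH2)-12-hydroxy-4-(TESO)dodeca-2,5,9-trienoate | COC(=O)/C(CBr)=C/[C@H](O[Si](CC)(CC)CC)/C=C(/CO[Si](c1ccccc1)(c1ccccc1)C(C)(C)C)CC/C=C(/CO[Si](C)(C)C(C)(C)C)CCO
F7 | step 15 | methyl (R,2Z,5E,9E)-2-(bromomethyl)-10-(TBSOCH2)-6-(TBDPSOCH2)-12-oxo-4-(TESO)dodeca-2,5,9-trienoate | COC(=O)/C(CBr)=C/[C@H](O[Si](CC)(CC)CC)/C=C(/CO[Si](c1ccccc1)(c1ccccc1)C(C)(C)C)CC/C=C(/CO[Si](C)(C)C(C)(C)C)CC=O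
F8 | step 15 | methyl (6R,7S,8S,1(10)E,4E)-8-hydroxy-6-(TESO)-14-(TBSO)-15-(TBDPSO)germacra-1(10),4,11(13)-trien-12-oate | C=C(C(=O)OC)[C@H]1[C@@H](O)C/C(CO[Si](C)(C)C(C)(C)C)=C\CC/C(CO[Si](c2ccccc2)(c2ccccc2)C(C)(C)C)=C\[C@H]1O[Si](CC)(CC)CC
F9 | step 15 | methyl (6R,7S,8S,1(10)E,4E)-8-(3-methylbutanoyloxy)-6-(TESO)-14-(TBSO)-15-(TBDPSO)germacra-1(10),4,11(13)-trien-12-oate | C=C(C(=O)OC)[C@H]1[C@@H](OC(=O)CC(C)C)C/C(CO[Si](C)(C)C(C)(C)C)=C\CC/C(CO[Si](c2ccccc2)(c2ccccc2)C(C)(C)C)=C\[C@H]1O[Si](CC)(CC)CC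
F10 | step 17 | (6S,7S,8S,1(10)E,4E)-6,8-dihydroxy-14-(TBSO)-15-(TBDPSO)germacra-1(10),4,11(13)-trien-12-oic acid | OC(=O)C(=C)[C@H]1[C@@H](O)C/C(CO[Si](C)(C)C(C)(C)C)=C\CC/C(CO[Si](c2ccccc2)(c2ccccc2)C(C)(C)C)=C\[C@@H]1O
F11 | step 9 | methyl (S,2Z,5E,9E)-2-(benzyldimethylsilyl)-10-(TBSOCH2)-6-(TBDPSOCH2)-4-hydroxy-12-(PMBO)dodeca-2,5,9-trienoate | COC(=O)/C([Si](C)(C)Cc1ccccc1)=C/[C@@H](O)/C=C(/CO[Si](c1ccccc1)(c1ccccc1)C(C)(C)C)CC/C=C(/CO[Si](C)(C)C(C)(C)C)CCOCc1ccc(OC)cc1
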